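Assumption: compounds 2, 12 and 17 are bought as silyl derivatives; the silyl groups are protecting groups of methyl acetate enolate, propynal and 4-bromophenol.

**Retrosynthetic overview**
1. Triene: two Sonogashira couplings join a core alkyne and a side-chain alkyne to (Z)-1,2-dichloroethene; cis-reduction of both triple bonds with activated zinc and one global fluoride deprotection finish the synthesis.
2. Ring order: bought cyclopentenone ring → one-carbon ring expansion to a cyclohexenone template (tertiary carbinol set there) → key step: Lewis-acid 1,2-shift of an epoxy silyl ether, contracting back to the cyclopentane with the extruded carbon as a trans formyl group → cyclohexene closed last by intramolecular SN2 alkylation of an ester enolate on a propargylic mesylate.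
3. Aryl carbinol: ring ester → Weinreb amide → aryl ketone → CBS reduction.
4. Side chain: organocatalytic anti cross-aldol, Brown allylation, cross-metathesis with methacrolein, Still–Gennari olefination.

**Route**

Step 1
Reactants: 1 4,4-dimethylcyclopent-2-en-1-one; 2 1-methoxy-1-(trimethylsilyloxy)ethene
Product: 3 methyl 2-[(1R)-5,5-dimethyl-3-(trimethylsilyloxy)cyclopent-2-en-1-yl]acetate
Conditions: Corey oxazaborolidinium triflimide (10 mol%, enantiomer giving 1R), Ph3PO (20 mol%), toluene, −40 °C; non-aqueous work-up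
Reagents that add atoms: none
Why: Catalytic asymmetric Mukaiyama–Michael addition; the chiral cationic boron Lewis acid shields one enone face and so sets C-1, and silyl transfer gives the regiodefined enol ether needed next.

Step 2
Reactants: 3
Product: 4 methyl 2-[(1R,2R,5R)-3,3-dimethyl-5-(trimethylsilyloxy)bicyclo[3.1.0]hexan-2-yl]acetate
Conditions: Et2Zn, CH2I2, CH2Cl2, 0 °C
Reagents that add atoms: diiodomethane ICI
Why: Furukawa–Simmons–Smith cyclopropanation of the electron-rich enol ether, anti to the neighbouring side chain (both new centres are erased in step 3).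

Step 3
Reactants: 4
Product: 6 methyl 2-[(1R)-6,6-dimethyl-4-oxocyclohex-2-en-1-yl]acetate, via chloro ketone 5 (not isolated)
Conditions: FeCl3 (2.2 equiv), DMF, 0 °C; then NaOAc, MeOH, 65 °C
Reagents that add atoms: none
Why: Ito–Saegusa one-carbon ring expansion: one-electron oxidation of the siloxycyclopropane, β-scission of the internal bond to the ring-enlarged radical, chlorine transfer and loss of HCl give the cyclohexenone; the stereocentre is untouched.

Step 4
Reactants: 6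
Product: 7 methyl 2-[(1R,4R)-4-hydroxy-4,6,6-trimethylcyclohex-2-en-1-yl]acetate
Conditions: MeLi, CeCl3, THF, −78 °C
Reagents that add atoms: methyllithium [Li]C
Why: Organocerium 1,2-addition (ketone over ester, no conjugate addition); in the half-chair with the side chain pseudo-equatorial the axial C-6 methyl lies on the side-chain face and blocks it, so methyl enters from the other face and the hydroxyl is expected cis to the side chain (the opposite result of direct methyl addition to an α-substituted cyclopentanone).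

Step 5
Reactants: 7
Product: 8 methyl 2-[(1R,4R)-4-(tert-butyldimethylsilyloxy)-4,6,6-trimethylcyclohex-2-en-1-yl]acetate
Conditions: TBSOTf, 2,6-lutidine, CH2Cl2, −78 → 0 °C
Reagents that add atoms: tert-butyldimethylsilyl triflate CC(C)(C)[Si](C)(C)OS(=O)(=O)C(F)(F)F
Why: Silylation of the tertiary allylic alcohol with the silyl triflate; no stereocentre is affected.

Step 6
Reactants: 8
Product: 9 methyl 2-[(1R,2S,5R,6R)-5-(tert-butyldimethylsilyloxy)-3,3,5-trimethyl-7-oxabicyclo[4.1.0]heptan-2-yl]acetate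
Conditions: mCPBA, NaHCO3, CH2Cl2, 0 °C
Reagents that add atoms: 3-chloroperoxybenzoic acid OOC(=O)c1cccc(Cl)c1
Why: Prilezhaev epoxidation; the silyloxy group and the side chain sit on the same ring face, so the peracid attacks the other face and both epoxide centres are set trans to them.

Step 7
Reactants: 9
Product: 10 methyl 2-[(1R,2R,3R)-3-(tert-butyldimethylsilyloxy)-2-formyl-3,5,5-trimethylcyclopentyl]acetate
Conditions: MeAl(OAr)2 (Ar = 4-bromo-2,6-di-tert-butylphenyl; 2 equiv), CH2Cl2, −78 → −20 °C; aqueous HCl work-up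
Reagents that add atoms: none
Why: Proposed new method: a ring-contracting Maruoka–Yamamoto rearrangement in which a fully substituted silyloxy carbon migrates; the bulky aluminium Lewis acid opens the epoxide at the carbon remote from the silyloxy group (the nearer C–O bond is inductively deactivated), the electron-rich silyloxy-bearing ring carbon shifts anti to the breaking C–O bond (inversion there, retention at the migrating carbon) and the other epoxide carbon becomes the formyl group, so the cyclohexane contracts to the cyclopentane with CHO trans to both OSi and the side chain; closest known reaction: the MABR-promoted semipinacol 1,2-shift of open-chain epoxy silyl ethers to β-silyloxy aldehydes.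

Step 8
Reactants: 10
Product: 11 methyl 2-[(1R,2S,3R)-3-(tert-butyldimethylsilyloxy)-2-[(1Z)-2-iodoprop-1-en-1-yl]-3,5,5-trimethylcyclopentyl]acetate
Conditions: [Ph3PCH(I)CH3]I, NaN(SiMe3)2, THF, −78 °C
Reagents that add atoms: (1-iodoethyl)triphenylphosphonium iodide CC(I)[P+](c1ccccc1)(c1ccccc1)c1ccccc1.[I-]
Why: Stork–Zhao-type Wittig olefination with the α-iodo ylide; the kinetic cis-oxaphosphetane gives the (Z)-vinyl iodide (ring carbon cis to iodine).

Step 9
Reactants: 11; 12 3-(trimethylsilyl)prop-2-ynal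
Product: 13 methyl 2-[(1R,2R,3R)-3-(tert-butyldimethylsilyloxy)-2-[(1Z,3R)-3-hydroxy-2-methyl-5-(trimethylsilyl)pent-1-en-4-yn-1-yl]-3,5,5-trimethylcyclopentyl]acetate
Conditions: CrCl2 (3 equiv), NiCl2 (2 mol%), Kishi oxazoline–sulfonamide ligand (enantiomer giving 3R), Et3N, THF/MeCN, rt
Reagents that add atoms: none
Why: Asymmetric Nozaki–Hiyama–Kishi coupling; the alkenylchromium species adds to the ynal with retention of alkene geometry and the chiral sulfonamide ligand on chromium sets the carbinol centre by reagent control.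

Step 10
Reactants: 13
Product: 14 methyl 2-[(1R,2R,3R)-3-(tert-butyldimethylsilyloxy)-2-[(1Z,3R)-3-(methanesulfonyloxy)-2-methyl-5-(trimethylsilyl)pent-1-en-4-yn-1-yl]-3,5,5-trimethylcyclopentyl]acetate
Conditions: MsCl, Et3N, CH2Cl2, −40 °C; used crude
Reagents that add atoms: methanesulfonyl chloride CS(=O)(=O)Cl
Why: Mesylation of the secondary alcohol with retention, making the propargylic carbon an SN2 electrophile.

Step 11
Reactants: 14
Product: 15 methyl (1R,3aS,4R,5S,7aR)-1-(tert-butyldimethylsilyloxy)-1,3,3,6-tetramethyl-5-[(trimethylsilyl)ethynyl]-2,3,3a,4,5,7a-hexahydro-1H-indene-4-carboxylate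
Conditions: KN(SiMe3)2, THF, −78 → −20 °C
Reagents that add atoms: none
Why: Intramolecular 6-exo-tet SN2 alkylation of the ester enolate (the Z-alkene holds the electrophile in reach; SN2′ modes would give four- or eight-membered rings); inversion at the propargylic carbon sets C-5, and the ester takes the equatorial position (any C-4 epimer converges at ketone 19).

Step 12
Reactants: 15
Product: 16 (1R,3aS,4R,5S,7aR)-1-(tert-butyldimethylsilyloxy)-N-methoxy-N,1,3,3,6-pentamethyl-5-[(trimethylsilyl)ethynyl]-2,3,3a,4,5,7a-hexahydro-1H-indene-4-carboxamide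
Conditions: MeNH(OMe)·HCl, i-PrMgCl, THF, −20 °C
Reagents that add atoms: N,O-dimethylhydroxylamine hydrochloride CNOC.Cl
Why: Weinreb amidation of the ester by the magnesium amide; no stereocentre changes.

Step 13
Reactants: 16; 17 (4-bromophenoxy)(tert-butyl)dimethylsilane
Product: 19 [(1R,3aS,4R,5S,7aR)-1-(tert-butyldimethylsilyloxy)-1,3,3,6-tetramethyl-5-[(trimethylsilyl)ethynyl]-2,3,3a,4,5,7a-hexahydro-1H-inden-4-yl][4-(tert-butyldimethylsilyloxy)phenyl]methanone, via aryllithium 18 (not isolated)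
Conditions: 17, n-BuLi, THF, −78 °C; then 16, −78 → 0 °C; NH4Cl; DBU (cat.), CH2Cl2
Reagents that add atoms: none
Why: Aryllithium addition to the Weinreb amide stops at the ketone through the stable chelate; C-4, now α to the ketone, equilibrates to the all-trans equatorial isomer.

Step 14
Reactants: 19
Product: 20 (S)-[(1R,3aR,4R,5S,7aR)-1-(tert-butyldimethylsilyloxy)-1,3,3,6-tetramethyl-5-[(trimethylsilyl)ethynyl]-2,3,3a,4,5,7a-hexahydro-1H-inden-4-yl][4-(tert-butyldimethylsilyloxy)phenyl]methanol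
Conditions: 2-methyl-CBS-oxazaborolidine (20 mol%, enantiomer giving the S carbinol), catecholborane, toluene, −78 °C
Reagents that add atoms: none
Why: Corey–Bakshi–Shibata reduction; with aryl as the large group the chosen catalyst enantiomer delivers hydride to the face that gives the (S)-carbinol, and catecholborane leaves alkene and alkyne alone.

Step 15
Reactants: 20
Product: 21 4-[(S)-[(1R,3aR,4R,5R,7aR)-1-(tert-butyldimethylsilyloxy)-5-ethynyl-1,3,3,6-tetramethyl-2,3,3a,4,5,7a-hexahydro-1H-inden-4-yl](hydroxy)methyl]phenol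
Conditions: K2CO3, MeOH, rt
Reagents that add atoms: none
Why: Base-catalysed methanolysis cleaves the alkynyl–silicon and aryl–O–silicon bonds only; the tertiary silyl ether stays.

Step 16
Reactants: 12; 22 propanal
Product: 23 (2S,3R)-3-hydroxy-2-methyl-5-(trimethylsilyl)pent-4-ynal
Conditions: (S)-α,α-bis[3,5-bis(trifluoromethyl)phenyl]-2-pyrrolidinemethanol (10 mol%), DMF, 4 °C
Reagents that add atoms: none
Why: Hayashi-type organocatalytic cross-aldol; the enamine of propanal adds to the hydrogen-bond-activated ynal through an anti transition state, setting both centres under catalyst control.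

Step 17
Reactants: 23
Product: 24 (2S,3R)-3-(tert-butyldimethylsilyloxy)-2-methyl-5-(trimethylsilyl)pent-4-ynal
Conditions: TBSOTf, 2,6-lutidine, CH2Cl2, −78 °C
Reagents that add atoms: tert-butyldimethylsilyl triflate CC(C)(C)[Si](C)(C)OS(=O)(=O)C(F)(F)F
Why: Low-temperature silylation stops retro-aldol and epimerisation of the β-hydroxy aldehyde.

Step 18
Reactants: 24
Product: 25 (4R,5R,6R)-6-(tert-butyldimethylsilyloxy)-5-methyl-8-(trimethylsilyl)oct-1-en-7-yn-4-ol
Conditions: (+)-Ipc2B(allyl) (from (−)-α-pinene), Et2O, −78 °C; NaOH, H2O2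
Reagents that add atoms: B-allyldiisopinocampheylborane C=CCB(C1CC2CC(C1C)C2(C)C)C1CC2CC(C1C)C2(C)C
Why: Brown allylation through a chair six-membered transition state; reagent control overrides the Felkin preference and sets the carbinol anti to the methyl group (anti,anti triad).

Step 19
Reactants: 25
Product: 26 (4R,5R,6R)-6-(tert-butyldimethylsilyloxy)-5-methyl-4-(triethylsilyloxy)-8-(trimethylsilyl)oct-1-en-7-yne
Conditions: TESOTf, 2,6-lutidine, CH2Cl2, −78 °C
Reagents that add atoms: triethylsilyl triflate CC[Si](CC)(CC)OS(=O)(=O)C(F)(F)F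
Why: Silylation of the secondary alcohol; no stereocentre changes.

Step 20
Reactants: 26; 27 methacrolein
Product: 28 (2E,5R,6R,7R)-7-(tert-butyldimethylsilyloxy)-2,6-dimethyl-5-(triethylsilyloxy)-9-(trimethylsilyl)non-2-en-8-ynal
Conditions: second-generation Hoveyda–Grubbs catalyst (5 mol%), methacrolein (5 equiv), CH2Cl2, 40 °C
Reagents that add atoms: none
Why: Olefin cross-metathesis of a terminal alkene with methacrolein gives the thermodynamically favoured (E)-trisubstituted enal; the silyl-capped alkyne is inert.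

Step 21
Reactants: 28
Product: 29 2-(trimethylsilyl)ethyl (2Z,4E,7R,8R,9R)-9-(tert-butyldimethylsilyloxy)-4,8-dimethyl-7-(triethylsilyloxy)-11-(trimethylsilyl)undeca-2,4-dien-10-ynoate
Conditions: (CF3CH2O)2P(O)CH2CO2CH2CH2SiMe3, KN(SiMe3)2, 18-crown-6, THF, −78 °C
Reagents that add atoms: 2-(trimethylsilyl)ethyl 2-[bis(2,2,2-trifluoroethoxy)phosphoryl]acetate C[Si](C)(C)CCOC(=O)CP(=O)(OCC(F)(F)F)OCC(F)(F)F
Why: Still–Gennari olefination; fast irreversible elimination from the kinetic adduct of the electron-poor phosphonate gives the (2Z)-enoate.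

Step 22
Reactants: 29
Product: 30 2-(trimethylsilyl)ethyl (2Z,4E,7R,8R,9R)-9-(tert-butyldimethylsilyloxy)-4,8-dimethyl-7-(triethylsilyloxy)undeca-2,4-dien-10-ynoate
Conditions: AgNO3 (10 mol%), acetone/H2O, rt
Reagents that add atoms: none
Why: Silver-catalysed protodesilylation is selective for the alkynyl C–Si bond and spares the silyl ethers and the silylethyl ester.

Step 23
Reactants: 30; 31 (Z)-1,2-dichloroethene
Product: 32 2-(trimethylsilyl)ethyl (2Z,4E,7R,8R,9R,12Z)-9-(tert-butyldimethylsilyloxy)-13-chloro-4,8-dimethyl-7-(triethylsilyloxy)trideca-2,4,12-trien-10-ynoate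
Conditions: 31 (5 equiv), Pd(PPh3)4 (5 mol%), CuI (10 mol%), n-BuNH2, Et2O, rt
Reagents that add atoms: none
Why: Sonogashira coupling with excess cis-dichloroethene gives the mono-coupled chloroenyne with retention of the Z geometry.

Step 24
Reactants: 32; 21
Product: 33 2-(trimethylsilyl)ethyl (2Z,4E,7R,8R,9R,12Z)-9-(tert-butyldimethylsilyloxy)-15-[(1R,3aR,4R,5S,7aR)-1-(tert-butyldimethylsilyloxy)-4-[(S)-hydroxy(4-hydroxyphenyl)methyl]-1,3,3,6-tetramethyl-2,3,3a,4,5,7a-hexahydro-1H-inden-5-yl]-4,8-dimethyl-7-(triethylsilyloxy)pentadeca-2,4,12-triene-10,14-diynoate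
Conditions: Pd(PPh3)4 (5 mol%), CuI (10 mol%), n-BuNH2, THF, rt
Reagents that add atoms: none
Why: Second Sonogashira coupling of the activated (Z)-chloroenyne joins the two fragments with retention of the central Z alkene; free OH groups are tolerated.

Step 25
Reactants: 33
Product: 34 2-(trimethylsilyl)ethyl (2Z,4E,7R,8R,9S,10Z,12Z,14Z)-9-(tert-butyldimethylsilyloxy)-15-[(1R,3aR,4R,5S,7aR)-1-(tert-butyldimethylsilyloxy)-4-[(S)-hydroxy(4-hydroxyphenyl)methyl]-1,3,3,6-tetramethyl-2,3,3a,4,5,7a-hexahydro-1H-inden-5-yl]-4,8-dimethyl-7-(triethylsilyloxy)pentadeca-2,4,10,12,14-pentaenoate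
Conditions: Zn dust activated with Cu(OAc)2 and AgNO3, MeOH/H2O 1:1, rt, dark
Reagents that add atoms: none
Why: Boland reduction; activated zinc reduces only the two conjugated triple bonds by cis hydrogen delivery, giving the (Z,Z,Z)-triene and leaving the dienoate untouched.

Step 26
Reactants: 34
Product: 35 (2Z,4E,7R,8R,9S,10Z,12Z,14Z)-7,9-dihydroxy-15-[(1R,3aR,4R,5S,7aR)-1-hydroxy-4-[(S)-hydroxy(4-hydroxyphenyl)methyl]-1,3,3,6-tetramethyl-2,3,3a,4,5,7a-hexahydro-1H-inden-5-yl]-4,8-dimethylpentadeca-2,4,10,12,14-pentaenoic acid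
Conditions: (Me2N)3S+ Me3SiF2− (TASF, 8 equiv), DMF, 0 → 40 °C; pH 5 buffer
Reagents that add atoms: none
Why: Fluoride-mediated global desilylation removes the three silyl ethers and, by β-elimination, the silylethyl ester in one non-acidic operation that does not touch any stereocentre or alkene.

**Compound list**
1 | 4,4-dimethylcyclopent-2-en-1-one | CC1(C)CC(=O)C=C1 | starting material
2 | 1-methoxy-1-(trimethylsilyloxy)ethene | COC(=C)O[Si](C)(C)C | starting material
3 | methyl 2-[(1R)-5,5-dimethyl-3-(trimethylsilyloxy)cyclopent-2-en-1-yl]acetate | COC(=O)C[C@@H]1C=C(O[Si](C)(C)C)CC1(C)C | intermediate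
4 | methyl 2-[(1R,2R,5R)-3,3-dimethyl-5-(trimethylsilyloxy)bicyclo[3.1.0]hexan-2-yl]acetate | COC(=O)C[C@@H]1[C@H]2C[C@@]2(O[Si](C)(C)C)CC1(C)C | intermediate
5 | methyl 2-[(1S,2RS)-2-chloro-6,6-dimethyl-4-oxocyclohexyl]acetate | COC(=O)C[C@@H]1C(Cl)CC(=O)CC1(C)C | intermediate
6 | methyl 2-[(1R)-6,6-dimethyl-4-oxocyclohex-2-en-1-yl]acetate | COC(=O)C[C@@H]1C=CC(=O)CC1(C)C | intermediate
7 | methyl 2-[(1R,4R)-4-hydroxy-4,6,6-trimethylcyclohex-2-en-1-yl]acetate (OH cis to side chain) | COC(=O)C[C@@H]1C=C[C@](C)(O)CC1(C)C | intermediate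
8 | methyl 2-[(1R,4R)-4-(tert-butyldimethylsilyloxy)-4,6,6-trimethylcyclohex-2-en-1-yl]acetate | COC(=O)C[C@@H]1C=C[C@](C)(O[Si](C)(C)C(C)(C)C)CC1(C)C | intermediate
9 | methyl 2-[(1R,2S,5R,6R)-5-(tert-butyldimethylsilyloxy)-3,3,5-trimethyl-7-oxabicyclo[4.1.0]heptan-2-yl]acetate (epoxide trans to OSi and side chain) | COC(=O)C[C@@H]1[C@H]2O[C@H]2[C@](C)(O[Si](C)(C)C(C)(C)C)CC1(C)C | intermediate
10 | methyl 2-[(1R,2R,3R)-3-(tert-butyldimethylsilyloxy)-2-formyl-3,5,5-trimethylcyclopentyl]acetate | COC(=O)C[C@@H]1[C@@H](C=O)[C@](C)(O[Si](C)(C)C(C)(C)C)CC1(C)C | intermediate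
11 | methyl 2-[(1R,2S,3R)-3-(tert-butyldimethylsilyloxy)-2-[(1Z)-2-iodoprop-1-en-1-yl]-3,5,5-trimethylcyclopentyl]acetate | COC(=O)C[C@@H]1[C@@H](/C=C(/C)I)[C@](C)(O[Si](C)(C)C(C)(C)C)CC1(C)C | intermediate
12 | 3-(trimethylsilyl)prop-2-ynal | C[Si](C)(C)C#CC=O | starting material
13 | methyl 2-[(1R,2R,3R)-3-(tert-butyldimethylsilyloxy)-2-[(1Z,3R)-3-hydroxy-2-methyl-5-(trimethylsilyl)pent-1-en-4-yn-1-yl]-3,5,5-trimethylcyclopentyl]acetate | COC(=O)C[C@@H]1[C@@H](/C=C(/C)[C@@H](O)C#C[Si](C)(C)C)[C@](C)(O[Si](C)(C)C(C)(C)C)CC1(C)C | intermediate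
14 | methyl 2-[(1R,2R,3R)-3-(tert-butyldimethylsilyloxy)-2-[(1Z,3R)-3-(methanesulfonyloxy)-2-methyl-5-(trimethylsilyl)pent-1-en-4-yn-1-yl]-3,5,5-trimethylcyclopentyl]acetate | COC(=O)C[C@@H]1[C@@H](/C=C(/C)[C@@H](OS(C)(=O)=O)C#C[Si](C)(C)C)[C@](C)(O[Si](C)(C)C(C)(C)C)CC1(C)C | intermediate
15 | methyl (1R,3aS,4R,5S,7aR)-1-(tert-butyldimethylsilyloxy)-1,3,3,6-tetramethyl-5-[(trimethylsilyl)ethynyl]-2,3,3a,4,5,7a-hexahydro-1H-indene-4-carboxylate | CC1=C[C@@H]2[C@@H]([C@@H](C(=O)OC)[C@@H]1C#C[Si](C)(C)C)C(C)(C)C[C@@]2(C)O[Si](C)(C)C(C)(C)C | intermediate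
16 | (1R,3aS,4R,5S,7aR)-1-(tert-butyldimethylsilyloxy)-N-methoxy-N,1,3,3,6-pentamethyl-5-[(trimethylsilyl)ethynyl]-2,3,3a,4,5,7a-hexahydro-1H-indene-4-carboxamide | CC1=C[C@@H]2[C@@H]([C@@H](C(=O)N(C)OC)[C@@H]1C#C[Si](C)(C)C)C(C)(C)C[C@@]2(C)O[Si](C)(C)C(C)(C)C | intermediate
17 | (4-bromophenoxy)(tert-butyl)dimethylsilane | CC(C)(C)[Si](C)(C)Oc1ccc(Br)cc1 | starting material
18 | [4-(tert-butyldimethylsilyloxy)phenyl]lithium | CC(C)(C)[Si](C)(C)Oc1ccc([Li])cc1 | intermediate
19 | [(1R,3aS,4R,5S,7aR)-1-(tert-butyldimethylsilyloxy)-1,3,3,6-tetramethyl-5-[(trimethylsilyl)ethynyl]-2,3,3a,4,5,7a-hexahydro-1H-inden-4-yl][4-(tert-butyldimethylsilyloxy)phenyl]methanone | CC1=C[C@@H]2[C@@H]([C@@H](C(=O)c3ccc(O[Si](C)(C)C(C)(C)C)cc3)[C@@H]1C#C[Si](C)(C)C)C(C)(C)C[C@@]2(C)O[Si](C)(C)C(C)(C)C | intermediate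
20 | (S)-[(1R,3aR,4R,5S,7aR)-1-(tert-butyldimethylsilyloxy)-1,3,3,6-tetramethyl-5-[(trimethylsilyl)ethynyl]-2,3,3a,4,5,7a-hexahydro-1H-inden-4-yl][4-(tert-butyldimethylsilyloxy)phenyl]methanol | CC1=C[C@@H]2[C@@H]([C@@H]([C@H](O)c3ccc(O[Si](C)(C)C(C)(C)C)cc3)[C@@H]1C#C[Si](C)(C)C)C(C)(C)C[C@@]2(C)O[Si](C)(C)C(C)(C)C | intermediate
21 | 4-[(S)-[(1R,3aR,4R,5R,7aR)-1-(tert-butyldimethylsilyloxy)-5-ethynyl-1,3,3,6-tetramethyl-2,3,3a,4,5,7a-hexahydro-1H-inden-4-yl](hydroxy)methyl]phenol | CC1=C[C@@H]2[C@@H]([C@@H]([C@H](O)c3ccc(O)cc3)[C@@H]1C#C)C(C)(C)C[C@@]2(C)O[Si](C)(C)C(C)(C)C | intermediate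
22 | propanal | CCC=O | starting material
23 | (2S,3R)-3-hydroxy-2-methyl-5-(trimethylsilyl)pent-4-ynal | O=C[C@@H](C)[C@@H](O)C#C[Si](C)(C)C | intermediate
24 | (2S,3R)-3-(tert-butyldimethylsilyloxy)-2-methyl-5-(trimethylsilyl)pent-4-ynal | O=C[C@@H](C)[C@@H](O[Si](C)(C)C(C)(C)C)C#C[Si](C)(C)C | intermediate
25 | (4R,5R,6R)-6-(tert-butyldimethylsilyloxy)-5-methyl-8-(trimethylsilyl)oct-1-en-7-yn-4-ol | C=CC[C@@H](O)[C@@H](C)[C@@H](O[Si](C)(C)C(C)(C)C)C#C[Si](C)(C)C | intermediate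
26 | (4R,5R,6R)-6-(tert-butyldimethylsilyloxy)-5-methyl-4-(triethylsilyloxy)-8-(trimethylsilyl)oct-1-en-7-yne | C=CC[C@@H](O[Si](CC)(CC)CC)[C@@H](C)[C@@H](O[Si](C)(C)C(C)(C)C)C#C[Si](C)(C)C | intermediate
27 | methacrolein (2-methylprop-2-enal) | CC(=C)C=O | starting material
28 | (2E,5R,6R,7R)-7-(tert-butyldimethylsilyloxy)-2,6-dimethyl-5-(triethylsilyloxy)-9-(trimethylsilyl)non-2-en-8-ynal | O=C/C(C)=C/C[C@@H](O[Si](CC)(CC)CC)[C@@H](C)[C@@H](O[Si](C)(C)C(C)(C)C)C#C[Si](C)(C)C | intermediate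
29 | 2-(trimethylsilyl)ethyl (2Z,4E,7R,8R,9R)-9-(tert-butyldimethylsilyloxy)-4,8-dimethyl-7-(triethylsilyloxy)-11-(trimethylsilyl)undeca-2,4-dien-10-ynoate | C[Si](C)(C)CCOC(=O)/C=C\C(C)=C\C[C@@H](O[Si](CC)(CC)CC)[C@@H](C)[C@@H](O[Si](C)(C)C(C)(C)C)C#C[Si](C)(C)C | intermediate
30 | 2-(trimethylsilyl)ethyl (2Z,4E,7R,8R,9R)-9-(tert-butyldimethylsilyloxy)-4,8-dimethyl-7-(triethylsilyloxy)undeca-2,4-dien-10-ynoate | C[Si](C)(C)CCOC(=O)/C=C\C(C)=C\C[C@@H](O[Si](CC)(CC)CC)[C@@H](C)[C@@H](O[Si](C)(C)C(C)(C)C)C#C | intermediate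
31 | (Z)-1,2-dichloroethene | Cl/C=C\Cl | starting material
32 | 2-(trimethylsilyl)ethyl (2Z,4E,7R,8R,9R,12Z)-9-(tert-butyldimethylsilyloxy)-13-chloro-4,8-dimethyl-7-(triethylsilyloxy)trideca-2,4,12-trien-10-ynoate | C[Si](C)(C)CCOC(=O)/C=C\C(C)=C\C[C@@H](O[Si](CC)(CC)CC)[C@@H](C)[C@@H](O[Si](C)(C)C(C)(C)C)C#C/C=C\Cl | intermediate
33 | protected enediyne (name as in step 24) | CC1=C[C@@H]2[C@@H]([C@@H]([C@H](O)c3ccc(O)cc3)[C@@H]1C#C/C=C\C#C[C@H](O[Si](C)(C)C(C)(C)C)[C@H](C)[C@H](O[Si](CC)(CC)CC)C/C=C(C)/C=C\C(=O)OCC[Si](C)(C)C)C(C)(C)C[C@@]2(C)O[Si](C)(C)C(C)(C)C | intermediate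
34 | protected (Z,Z,Z)-triene (name as in step 25) | CC1=C[C@@H]2[C@@H]([C@@H]([C@H](O)c3ccc(O)cc3)[C@@H]1\C=C/C=C\C=C/[C@H](O[Si](C)(C)C(C)(C)C)[C@H](C)[C@H](O[Si](CC)(CC)CC)C/C=C(C)/C=C\C(=O)OCC[Si](C)(C)C)C(C)(C)C[C@@]2(C)O[Si](C)(C)C(C)(C)C | intermediate
35 | (2Z,4E,7R,8R,9S,10Z,12Z,14Z)-7,9-dihydroxy-15-[(1R,3aR,4R,5S,7aR)-1-hydroxy-4-[(S)-hydroxy(4-hydroxyphenyl)methyl]-1,3,3,6-tetramethyl-2,3,3a,4,5,7a-hexahydro-1H-inden-5-yl]-4,8-dimethylpentadeca-2,4,10,12,14-pentaenoic acid | CC1=C[C@@H]2[C@@H]([C@@H]([C@H](O)c3ccc(O)cc3)[C@@H]1\C=C/C=C\C=C/[C@H](O)[C@H](C)[C@H](O)C/C=C(C)/C=C\C(=O)O)C(C)(C)C[C@@]2(C)O | target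

**Step count and risks**
Total: 26 steps. Longest linear sequence: 18 steps (steps 1–15, then 24, 25, 26).

Three steps most likely to fail:

Step 7 (the proposed new rearrangement; risks are hydride shift to a ketone or migration of a group from the silyloxy carbon). Fallback, from 8 back to 10, by known chemistry: oxidative ring contraction of cyclohexene 8 with Tl(NO3)3·3H2O in MeOH/HC(OMe)3 (methoxythallation, 1,2-shift of a ring carbon with loss of monovalent thallium; either possible ring-carbon shift gives the same constitution) affords the acetal methyl 2-[(1R,2RS,3R)-3-(tert-butyldimethylsilyloxy)-2-(dimethoxymethyl)-3,5,5-trimethylcyclopentyl]acetate F1. PPTS in wet acetone, then a trace of DBU to equilibrate the α-centre to the trans aldehyde, returns 10.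

Step 9 (diastereocontrol of the asymmetric chromium-mediated coupling). Fallback, from 11 and 12 back to 13: ligand-free CrCl2/NiCl2 coupling in DMSO gives the carbinol as an epimer mixture, methyl 2-[(1R,2R,3R)-3-(tert-butyldimethylsilyloxy)-2-[(1Z,3RS)-3-hydroxy-2-methyl-5-(trimethylsilyl)pent-1-en-4-yn-1-yl]-3,5,5-trimethylcyclopentyl]acetate F2. Dess–Martin periodinane oxidises it to the ynone methyl 2-[(1R,2R,3R)-3-(tert-butyldimethylsilyloxy)-2-[(1Z)-2-methyl-3-oxo-5-(trimethylsilyl)pent-1-en-4-yn-1-yl]-3,5,5-trimethylcyclopentyl]acetate F3. Noyori transfer hydrogenation with RuCl(p-cymene)[(R,R)-TsDPEN] (enantiomer chosen for the 3R carbinol) in HCO2H/Et3N then sets the centre by reagent control and gives 13.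

Step 14 (CBS face selectivity with an α-branched alkyl group next to the aryl ketone). Fallback, from 15 back to 20, bypassing 16 and 19: i-Bu2AlH at −78 °C reduces ester 15 to the aldehyde (1R,3aS,4R,5S,7aR)-1-(tert-butyldimethylsilyloxy)-1,3,3,6-tetramethyl-5-[(trimethylsilyl)ethynyl]-2,3,3a,4,5,7a-hexahydro-1H-indene-4-carbaldehyde F4. The Grignard reagent [4-(tert-butyldimethylsilyloxy)phenyl]magnesium bromide F5 (from 17 and Mg) is then added with Ti(OiPr)4 and a catalytic H8-BINOL-type ligand (Harada's catalytic asymmetric aryl Grignard addition, ligand enantiomer chosen for the S carbinol) to give 20 directly.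

Further compounds
F1 | step 7 | methyl 2-[(1R,2RS,3R)-3-(tert-butyldimethylsilyloxy)-2-(dimethoxymethyl)-3,5,5-trimethylcyclopentyl]acetate | COC(=O)C[C@@H]1C(C(OC)OC)[C@](C)(O[Si](C)(C)C(C)(C)C)CC1(C)C
F2 | step 9 | methyl 2-[(1R,2R,3R)-3-(tert-butyldimethylsilyloxy)-2-[(1Z,3RS)-3-hydroxy-2-methyl-5-(trimethylsilyl)pent-1-en-4-yn-1-yl]-3,5,5-trimethylcyclopentyl]acetate | COC(=O)C[C@@H]1[C@@H](/C=C(/C)C(O)C#C[Si](C)(C)C)[C@](C)(O[Si](C)(C)C(C)(C)C)CC1(C)C
F3 | step 9 | methyl 2-[(1R,2R,3R)-3-(tert-butyldimethylsilyloxy)-2-[(1Z)-2-methyl-3-oxo-5-(trimethylsilyl)pent-1-en-4-yn-1-yl]-3,5,5-trimethylcyclopentyl]acetate | COC(=O)C[C@@H]1[C@@H](/C=C(/C)C(=O)C#C[Si](C)(C)C)[C@](C)(O[Si](C)(C)C(C)(C)C)CC1(C)C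
F4 | step 14 | (1R,3aS,4R,5S,7aR)-1-(tert-butyldimethylsilyloxy)-1,3,3,6-tetramethyl-5-[(trimethylsilyl)ethynyl]-2,3,3a,4,5,7a-hexahydro-1H-indene-4-carbaldehyde | CC1=C[C@@H]2[C@@H]([C@@H](C=O)[C@@H]1C#C[Si](C)(C)C)C(C)(C)C[C@@]2(C)O[Si](C)(C)C(C)(C)C
F5 | step 14 | [4-(tert-butyldimethylsilyloxy)phenyl]magnesium bromide | CC(C)(C)[Si](C)(C)Oc1ccc([Mg]Br)cc1
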